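The numbers in the tables stem from a simulated flask from invented constants; noise was put on by code.

Late in the ochre flask, long after its last reading at 12.0 h, what matters is how far the rise of open trimer has slowed, so that is what to watch and what we reckon here.

| setting | ochre | teal | flask |
|---|---|---|---|
| substrate | 1.5 M | 0.75 M | 1.5 M |
| remark | the very flask that is asked about, followed so far | run made earlier |  |
| time |  |  | 40 h |

| run | time / h | substrate / % | ring / % | open trimer / % | open dimer / % |
|---|---|---|---|---|---|
| ochre | 0.833 | 59 | 33 | 4 | 5 |
| ochre | 2.50 | 48 | 30 | 9 | 7 |
| ochre | 4.00 | 44 | 28 | 21 | 7 |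
| ochre | 6.00 | 39 | 26 | 29 | 9 |
| ochre | 10.0 | 30 | 20 | 44 | 7 |
| ochre | 12.0 | 27 | 16 | 51 | 7 |
| teal | 1.00 | 60 | 33 | 0 | 6 |
| teal | 3.00 | 56 | 34 | 4 | 8 |
| teal | 6.00 | 46 | 33 | 15 | 9 |
| teal | 8.00 | 43 | 28 | 19 | 10 |
| teal | 12.0 | 39 | 26 | 29 | 9 |
| teal | 15.0 | 36 | 23 | 38 | 10 |

(readings scatter by 1.5 percentage points)

- percentages count the substrate that a species holds: one open dimer counts as two
- percentages count the substrate that a species holds: one open trimer counts as three

1. the largest share of what was charged as substrate, at 40 h belongs to (ring / substrate / open dimer / open trimer)
2. the largest share itself, whichever of these holds it, in percent of the substrate charged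

Take the unfinished share, meaning everything not yet open trimer, and follow one over that share against time (the usual second-order plot). Its rise per hour, with teal scaled up by the ratio of charges, is:

ochre, 4.00 h to 12.0 h: 0.0969 /h

teal, 6.00 h to 15.0 h: 0.0970 /h

The two runs agree, so we keep their mean, 0.0969 /h, and call it the climb: the hourly rise of one over the unfinished share at a charge of 1.5 M.

A second way parts from this. A straight line through the same ochre readings of open trimer reaches the whole charge at 25.1 h, well before 40 h. We hold the teal run against this line. At half the charge of the ochre run, the teal run took twice the time to read the same open trimer, 29% at 12.0 h against 29% at 6.00 h. So we take the pace to follow the amount present, and to sink as the unfinished share sinks. From the last ochre reading: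

one over the unfinished share at 40 h: 2.04 + 0.0969 /h × 28.0 h = 4.75

For the ochre flask this gives open trimer 79.0%, by our reckoning the largest share.

The forecast says open trimer at 90%, within 80% to 97%, reading the run as “trimer-assisted (autocatalytic) growth”; our reckoning stands lower.

The ochre flask gives open trimer at 78.1%.

    substrate ⇌ ring (K = 0.640, k = 0.0180 /min)
    2 substrate → open dimer (k = 0.00100 /M/min)
    substrate + open dimer → open trimer (k = 0.0110 /M/min)

In the ochre flask, half of the turnover of the step from substrate and open dimer to open trimer, up to 40 h, was done by 8.48 h. Carried on to 400 h, the climb gives this flask 97.5% open trimer; the computed value is 97.4%.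

For a neighbour charged with 0.60 M of substrate we scale the climb by the charge, to 0.0388 /h, and so take its 40 h to match the ochre flask at 16.0 h, which gives an estimate of 58.8% open trimer. The computed result is 56.8%.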